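(The earlier runs and the new flask come from a simulation from invented constants; scatter was added.)

| flask | substrate | reagent | remark | time |
|---|---|---|---|---|
| red | 1 M | 0.80 equiv | run made earlier |  |
| teal | 2 M | 1.2 equiv | run made earlier |  |
| flask | 2.0 M | 0.800 equiv |  | 6.0 min |

| run | time / min | intermediate C / % | intermediate A / % | substrate / % | product / % | intermediate B / % |
|---|---|---|---|---|---|---|
| red | 0.250 | 2 | 5 | 91 | 1 | 0 |
| red | 0.417 | 3 | 10 | 91 | 0 | 3 |
| red | 0.667 | 2 | 11 | 85 | 1 | 2 |
| red | 1.00 | 7 | 14 | 80 | 0 | 3 |
| red | 1.50 | 8 | 17 | 76 | 0 | 3 |
| red | 2.50 | 13 | 16 | 63 | 1 | 6 |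
| red | 4.00 | 14 | 24 | 55 | 3 | 7 |
| teal | 0.250 | 1 | 14 | 83 | 1 | 1 |
| teal | 0.500 | 6 | 19 | 71 | 0 | 3 |
| teal | 1.00 | 9 | 30 | 57 | 0 | 10 |
| teal | 2.00 | 20 | 28 | 39 | 5 | 12 |
| teal | 4.00 | 18 | 26 | 23 | 14 | 12 |

(each reading ± 1.5 percentage points)

- the largest share of what was charged as substrate, at 6.0 min belongs to (substrate / intermediate C / intermediate B / intermediate A / product)
- the largest share itself, whichever of these holds it, in percent of the substrate charged

Start by counting reagent: take it that each substrate that reacts uses one. Per substrate consumed, the teal run reads more intermediate B plus product than the red run, 0.338 against 0.222 at their last readings; teal differs in both substrate and reagent, and I assume those two species hold a second reagent. The mean gives 1.28 reagent per substrate consumed, the reagent cost.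

Now draw the flask's curve. Teal's first reading gives a rate constant k of about 0.311 /M/min, so I put substrate in the flask falling at first at 0.497 /min. At 0.800 equiv reagent is the limiting reagent in the flask, and dividing its charge by the cost puts the level at which substrate stops, the floor, at 37.5%. Tie [reagent] to [substrate] through the cost and k[substrate][reagent] integrates in closed form: substrate relaxes onto the floor with constant 0.298 /min. The knee lies near 3.36 min, and at 6.0 min I get 41.9%. Intermediate A, taking teal's last ratio of intermediate C to it, comes to 24.7%, less than substrate, so I expect no crossing.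

The forecast also names substrate, at 33.5%, lower than my figure: “Substrate therefore stays largest, because the reagent is nearly exhausted”.

The flask gives substrate at 39.6%.

    reagent + intermediate A → intermediate B (k = 0.00460 /M/s)
    substrate + reagent → intermediate A (k = 0.00550 /M/s)
    intermediate B → product (k = 0.00580 /s)
    intermediate A ⇌ intermediate C (K = 0.650, k = 0.0140 /s)

In the flask, substrate + reagent ran early: by 3.00 min that step had 87% of its turnover up to 6.0 min behind it, with reagent at 20.1% of its charge. Reagent fell to 5.5% of its charge at 6.00 min, when the flask's cost stood at 1.25; at 60.0 min substrate in the flask holds 36.9% against the floor of 37.5%. The neighbour with 0.200 equiv has a floor of 84.4% at my cost, and at 6.00 min its substrate stands at 81.6% with a cost of 1.06.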